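Both substrates, in the proposed steps, meet the same free catalyst and the same coupling partner at each moment, so the ratio of their logarithmic losses should stay constant as the run slows. For each substrate that loss is the natural logarithm of its starting share over what remains. The ratio of left-handed to right-handed loss, s, is the selectivity factor, and the north run at 1.00 min reads 6.11.

| flask | left-handed substrate | right-handed substrate | coupling partner | free catalyst | impurity | remark | time |
|---|---|---|---|---|---|---|---|
| north | 0.020 M | 0.020 M | 0.040 M (fed, over 50 s) | 1 mM | 0.094 mM | run made earlier |  |
| west | 0.020 M | 0.020 M | 0.040 M (fed, over 50 s) | 1 mM | 0.21 mM | run made earlier |  |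
| south-east | 0.020 M | 0.020 M | 0.040 M (fed, over 50 s) | 0.50 mM | 0.14 mM | run made earlier |  |
| flask | 0.020 M | 0.020 M | 0.0400 M (fed, over 50 s) | 1.0 mM | 0.14 mM |  | 3.0 min |

| run | time / min | left-handed substrate / % | right-handed substrate / % |
|---|---|---|---|
| north | 0.500 | 31.0 | 45.8 |
| north | 1.00 | 9.8 | 38.3 |
| north | 1.50 | 5.2 | 33.5 |
| north | 2.00 | 5.3 | 28.5 |
| north | 2.50 | 1.3 | 29.7 |
| north | 3.00 | 1.1 | 26.7 |
| north | 4.00 | 0.7 | 23.7 |
| west | 0.250 | 43.7 | 47.8 |
| west | 0.417 | 34.9 | 45.8 |
| west | 0.667 | 23.5 | 45.1 |
| west | 1.00 | 13.5 | 40.0 |
| west | 1.50 | 8.6 | 35.4 |
| west | 2.50 | 2.2 | 29.9 |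
| west | 4.00 | 1.6 | 25.7 |
| south-east | 0.250 | 46.7 | 49.6 |
| south-east | 0.500 | 39.4 | 48.3 |
| south-east | 1.00 | 24.2 | 43.0 |
| south-east | 2.00 | 12.8 | 38.3 |
| south-east | 4.00 | 7.8 | 36.6 |

(standard deviation of a reading: 1 percentage point)

- free catalyst is single-handed; left-handed substrate and right-handed substrate are mirror images of each other, charged as a racemate, each of them at the stated concentration
- the analysis behind the earlier runs scatters by 1 percentage point, standard deviation
- steps that have been proposed: coupling partner + free catalyst + left-handed substrate -> free catalyst + left-handed product; coupling partner + free catalyst + right-handed substrate -> free catalyst + right-handed product; left-handed product <-> right-handed product; coupling partner + free catalyst -> spent catalyst A; free catalyst + impurity -> spent catalyst B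
- an excess is the difference of the two amounts in percent of their sum
- an excess is below zero if the other one leads

- part of the left-handed substrate and right-handed substrate charged together that has reacted at 3.0 min
- excess of left-handed product over right-handed product in the product at 3.0 min
- excess of right-handed substrate over left-handed substrate among what is left of the two at 3.0 min

I therefore follow one rate, that of λ, the logarithmic loss of right-handed substrate. In the north run it reads 0.358 min⁻¹ between 0.500 min and 1.00 min, but 0.119 min⁻¹ between 3.00 min and 4.00 min, a third of the earlier reading. The proposed step free catalyst + impurity counts one impurity against one free catalyst, so I call w the working catalyst, free catalyst charged minus impurity, which in the flask is a factor 0.860 of the charge. The accumulated rate in the north run reads 0.692 mM⁻¹ at 3.00 min, and this g is the logarithmic loss per mM of working catalyst at that time. At 4.00 min the same ratio reads 0.824 mM⁻¹, 0.842 mM⁻¹ and 0.867 mM⁻¹ in the north, west and south-east runs.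

For the flask, my reckoning gives λ = 0.596, so 27.6% right-handed and 1.31% left-handed substrate remain. That means c = 71.1% and eS = 90.9%. The readings hold no product, so I give no eP. The forecast says c = 71.3%, eS = 90% and eP = 35%, and adds: “Product racemization is invisible in substrate data”.

The flask gives c = 70.4%, eS = 88.1% and eP = −0.874%.

    coupling partner + free catalyst + left-handed substrate → free catalyst + left-handed product (k = 2400 M⁻² s⁻¹)
    coupling partner + free catalyst + right-handed substrate → free catalyst + right-handed product (k = 420 M⁻² s⁻¹)
    left-handed product ⇌ right-handed product (k = 0.0180 s⁻¹)
    coupling partner + free catalyst → spent catalyst A (k = 0.380 M⁻¹ s⁻¹)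
    free catalyst + impurity → spent catalyst B (k = 3700 M⁻¹ s⁻¹)

In the flask, λ comes to 0.586. The forecast and the flask part on eP: the relaxation half-life of left-handed and right-handed product by their interconversion alone, 0.321 min, is short against 3.0 min, and at that time the flask holds 34.9% left-handed and 35.5% right-handed product. In the neighbouring flask with 5.6 × 10⁻⁴ M of impurity, w is 0.440 mM, so g gives λ = 0.305 and 36.9% right-handed substrate; that neighbouring flask holds 35.2%.

(Readings and results were generated by integration with constants of no real substance.)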